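The plan builds the benzene ring last, around a terminal alkyne that already sits on furan C2 (2,4-disubstituted numbering). The feature exploited is the benzene ring itself. Its oxygens on C2' and C5' stand para to each other, and C1', ortho to the C2' oxygen, carries the furan. An alkenyl(methoxy)carbene complex of zerovalent chromium, a terminal alkyne and one CO ligand assemble exactly this pattern. In one operation the key step forms three C–C bonds, closes the six-membered ring and delivers the two oxygens differentiated as OSiMe3 and OMe. Its precursor is the finished furan half, (R)-1-(5-ethynylfuran-3-yl)-4-methylpent-3-enyl isovalerate, with stereocentre, ester and prenyl alkene already in place.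

Key step: step 9

Remark on the chemistry: the stereocentre is (R) (O > furan carbon > CH2 > H); the isovalerate is installed directly before the key step so that it never meets the aqueous acid or the K2CO3/MeOH of the earlier steps, and partial loss of the aryl silyl ether after the key step is harmless because the next step passes through the free phenol.

Step 1
Reactants: 1 4-methylpent-3-enoic acid
Product: 3 N-methoxy-N,4-dimethylpent-3-enamide, via acyl imidazolide 2 (not isolated)
Conditions: 1,1'-carbonyldiimidazole (1.1 equiv), CH2Cl2, 0 °C to rt; then MeNH(OMe)·HCl (1.2 equiv), rt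
Reagents that add atoms: N,O-dimethylhydroxylamine hydrochloride, CNOC.Cl; 1,1'-carbonyldiimidazole, O=C(n1ccnc1)n1ccnc1 (imidazolyl group of 2 only)
Why: Weinreb amide formation by imidazolide activation and aminolysis runs close to neutral, so the β,γ-alkene should not drift into conjugation with the carbonyl group.

Step 2
Reactants: 4 4-bromofuran-2-carbaldehyde
Product: 5 2-(4-bromofuran-2-yl)-1,3-dioxolane
Conditions: HOCH2CH2OH (3 equiv), p-TsOH·H2O (cat.), toluene, reflux, Dean–Stark
Reagents that add atoms: ethylene glycol, OCCO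
Why: Acid-catalysed acetalisation with azeotropic removal of water masks the formyl group so that it survives the organolithium and hydride steps that follow.

Step 3
Reactants: 5 2-(4-bromofuran-2-yl)-1,3-dioxolane; 3 N-methoxy-N,4-dimethylpent-3-enamide
Product: 7 1-[5-(1,3-dioxolan-2-yl)furan-3-yl]-4-methylpent-3-en-1-one, via 4-lithiofuran acetal 6 (not isolated)
Conditions: 5 (1.2 equiv), n-BuLi (1.15 equiv), THF, −78 °C; then 3 (1.0 equiv), −78 °C; AcOH/THF quench at −78 °C
Reagents that add atoms: n-butyllithium, [Li]CCCC (lithium of 6 only)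
Why: Bromine–lithium exchange at the furan β-carbon outruns deprotonation at −78 °C and the β-furyllithium holds its position at that temperature, the Weinreb ketone synthesis stops cleanly at the ketone, and the cold acidic quench keeps the alkene out of conjugation.

Step 4
Reactants: 7 1-[5-(1,3-dioxolan-2-yl)furan-3-yl]-4-methylpent-3-en-1-one
Product: 8 (R)-1-[5-(1,3-dioxolan-2-yl)furan-3-yl]-4-methylpent-3-en-1-ol
Conditions: (S)-Me-CBS oxazaborolidine (0.2 equiv), catecholborane (2 equiv), toluene, −78 to −40 °C; aqueous NaOH work-up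
Reagents that add atoms: none
Why: Corey–Bakshi–Shibata reduction, in which the ketone should bind to the (S)-oxazaborolidine–borane complex with the furyl group as the large and the CH2 chain as the small substituent, so hydride reaches the Si face and sets the (R) carbinol centre, while catecholborane at low temperature leaves the trisubstituted alkene and the acetal alone.

Step 5
Reactants: 8 (R)-1-[5-(1,3-dioxolan-2-yl)furan-3-yl]-4-methylpent-3-en-1-ol
Product: 9 (R)-4-(1-hydroxy-4-methylpent-3-enyl)furan-2-carbaldehyde
Conditions: PPTS (0.2 equiv), acetone–H2O (9:1), 45 °C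
Reagents that add atoms: water, O
Why: Acid-catalysed acetal hydrolysis, in which the furfural-type acetal ionises readily at the mild acidity of pyridinium tosylate whereas the β-furyl carbinol does not ionise and the prenyl alkene is not protonated, so the (R) centre is kept.

Step 6
Reactants: 9 (R)-4-(1-hydroxy-4-methylpent-3-enyl)furan-2-carbaldehyde
Product: 10 (R)-1-(5-ethynylfuran-3-yl)-4-methylpent-3-en-1-ol
Conditions: dimethyl (1-diazo-2-oxopropyl)phosphonate (1.3 equiv), K2CO3 (2 equiv), MeOH, 0 °C to rt
Reagents that add atoms: dimethyl (1-diazo-2-oxopropyl)phosphonate, CC(=O)C(=[N+]=[N-])P(=O)(OC)OC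
Why: Ohira–Bestmann variant of the Seyferth–Gilbert homologation, which turns a non-enolisable heteroaryl aldehyde into the terminal alkyne and tolerates a free secondary alcohol, whereas an ester at this position could suffer methanolysis.

Step 7
Reactants: 10 (R)-1-(5-ethynylfuran-3-yl)-4-methylpent-3-en-1-ol
Product: 11 (R)-1-(5-ethynylfuran-3-yl)-4-methylpent-3-enyl isovalerate
Conditions: isovaleric anhydride (1.3 equiv), Et3N (2 equiv), DMAP (0.1 equiv), CH2Cl2, 0 °C to rt
Reagents that add atoms: isovaleric anhydride, CC(C)CC(=O)OC(=O)CC(C)C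
Why: DMAP-catalysed acyl transfer acylates the oxygen only, so the C–O bond of the stereocentre is untouched, the (R) configuration is retained and the terminal alkyne is a spectator.

Step 8
Reactants: 12 (E)-(2-bromovinyl)trimethylsilane; 13 chromium hexacarbonyl, Cr(CO)6
Product: 16 pentacarbonyl[methoxy((E)-2-trimethylsilylvinyl)carbene]chromium, via (E)-2-trimethylsilylvinyllithium 14 (not isolated), via lithium acylchromate 15 (not isolated)
Conditions: t-BuLi (2 equiv), Et2O, −78 °C; Cr(CO)6, Et2O, 0 °C to rt; evaporate; Me3OBF4, CH2Cl2, 0 °C to rt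
Reagents that add atoms: trimethyloxonium tetrafluoroborate, C[O+](C)C.F[B-](F)(F)F; tert-butyllithium, [Li]C(C)(C)C (lithium of 14 and 15 only)
Why: Fischer carbene synthesis, in which bromine–lithium exchange at the sp2 carbon keeps the E geometry, the vinyllithium adds to a CO ligand of Cr(CO)6 and the hard Meerwein salt methylates the acylate oxygen.

Step 9
Reactants: 11 (R)-1-(5-ethynylfuran-3-yl)-4-methylpent-3-enyl isovalerate; 16 pentacarbonyl[methoxy((E)-2-trimethylsilylvinyl)carbene]chromium
Product: 20 (R)-1-{5-[5-methoxy-2-(trimethylsilyloxy)phenyl]furan-3-yl}-4-methylpent-3-enyl isovalerate, via dienylketene chromium complex 17 (not isolated), via silylcyclohexadienone chromium complex 18 (not isolated), via arene tricarbonylchromium complex 19 (not isolated)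
Conditions: 16 (1.3 equiv), THF (0.05 mol/L), 50 °C, Ar; then air, Et2O, rt; filtration through Et3N-deactivated SiO2
Reagents that add atoms: none
Why: Thermal loss of one cis CO from 16 opens a site for the alkyne of 11, which inserts into the Cr=C bond (carbene carbon to alkyne CH), and migration of a CO ligand onto the new furyl-bearing carbene carbon gives 17. The one new ring, the six-membered carbocycle, closes by a six-electron electrocyclisation of 17 that joins the ketene carbon to the silyl-bearing vinyl terminus and gives 18. A 1,3 shift of silicon from the sp3 ring carbon of 18 to the adjacent carbonyl oxygen aromatises the ring to 19, so the CO-derived oxygen emerges as OSiMe3 and the carbene oxygen as OMe, and air then strips the Cr(CO)3 unit to free 20. The closest known reaction type is the Dötz benzannulation of alkenyl(alkoxy)carbene complexes of zerovalent chromium with terminal alkynes, in the variant where a β-silylvinyl complex replaces the unstable parent vinyl complex. No lasting stereocentre is created, since the sp3 carbon of 18 is erased on aromatisation, and the (R) centre of 11 lies far from every reacting atom and sees only neutral, warm THF. The step needs regioselectivity, secured by the size difference at the terminal alkyne (H against furyl) that places the furyl-bearing carbon next to the CO-derived carbon, and chemoselectivity, secured because ester, furan and trisubstituted alkene do not compete with a terminal alkyne for the unsaturated chromium centre.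

Step 10
Reactants: 20 (R)-1-{5-[5-methoxy-2-(trimethylsilyloxy)phenyl]furan-3-yl}-4-methylpent-3-enyl isovalerate
Product: 22 (R)-1-[5-(3,6-dioxocyclohexa-1,4-dien-1-yl)furan-3-yl]-4-methylpent-3-enyl isovalerate, via 4-methoxyphenol 21 (not isolated)
Conditions: MeCN–H2O–AcOH (8:2:1), rt; then PhI(OAc)2 (1.1 equiv), 0 °C
Reagents that add atoms: water, O
Why: Aryl trimethylsilyl ethers hydrolyse readily in aqueous acetic acid, and the freed 4-methoxyphenol undergoes the trivalent-iodine oxidative demethylation to the p-quinone (water capture at the methoxy-bearing carbon, loss of methanol), which at 0 °C should be far faster than any attack of PhI(OAc)2 on the furan or the alkene.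

Step 11
Reactants: 22 (R)-1-[5-(3,6-dioxocyclohexa-1,4-dien-1-yl)furan-3-yl]-4-methylpent-3-enyl isovalerate
Product: 23 (R)-1-[5-(2,5-dihydroxyphenyl)furan-3-yl]-4-methylpent-3-enyl isovalerate (target)
Conditions: Na2S2O4 (excess), EtOAc–H2O, rt, Ar
Reagents that add atoms: none
Why: Dithionite reduction of a p-benzoquinone to the hydroquinone is a mild two-electron, two-proton process in a near-neutral two-phase system that leaves ester, alkene, furan and the (R) centre untouched.

Compound list
1 | 4-methylpent-3-enoic acid | CC(C)=CCC(=O)O | starting material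
2 | 1-(imidazol-1-yl)-4-methylpent-3-en-1-one (acyl imidazolide) | CC(C)=CCC(=O)n1ccnc1 | intermediate
3 | N-methoxy-N,4-dimethylpent-3-enamide | CC(C)=CCC(=O)N(C)OC | intermediate
4 | 4-bromofuran-2-carbaldehyde | O=Cc1cc(Br)co1 | starting material
5 | 2-(4-bromofuran-2-yl)-1,3-dioxolane | Brc1coc(C2OCCO2)c1 | intermediate
6 | [5-(1,3-dioxolan-2-yl)furan-3-yl]lithium | [Li]c1coc(C2OCCO2)c1 | intermediate
7 | 1-[5-(1,3-dioxolan-2-yl)furan-3-yl]-4-methylpent-3-en-1-one | CC(C)=CCC(=O)c1coc(C2OCCO2)c1 | intermediate
8 | (R)-1-[5-(1,3-dioxolan-2-yl)furan-3-yl]-4-methylpent-3-en-1-ol | CC(C)=CC[C@@H](O)c1coc(C2OCCO2)c1 | intermediate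
9 | (R)-4-(1-hydroxy-4-methylpent-3-enyl)furan-2-carbaldehyde | CC(C)=CC[C@@H](O)c1coc(C=O)c1 | intermediate
10 | (R)-1-(5-ethynylfuran-3-yl)-4-methylpent-3-en-1-ol | CC(C)=CC[C@@H](O)c1coc(C#C)c1 | intermediate
11 | (R)-1-(5-ethynylfuran-3-yl)-4-methylpent-3-enyl isovalerate | CC(C)=CC[C@@H](OC(=O)CC(C)C)c1coc(C#C)c1 | intermediate
12 | (E)-(2-bromovinyl)trimethylsilane | C[Si](C)(C)/C=C/Br | starting material
13 | chromium hexacarbonyl, Cr(CO)6 | [C-]#[O+].[C-]#[O+].[C-]#[O+].[C-]#[O+].[C-]#[O+].[C-]#[O+].[Cr] | starting material
14 | (E)-(2-trimethylsilylvinyl)lithium | [Li]/C=C/[Si](C)(C)C | intermediate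
15 | lithium pentacarbonyl[(E)-3-trimethylsilylacryloyl]chromate | [Li+].[O-]C(/C=C/[Si](C)(C)C)=[Cr](=C=O)(=C=O)(=C=O)(=C=O)=C=O | intermediate
16 | pentacarbonyl[methoxy((E)-2-trimethylsilylvinyl)carbene]chromium | COC(/C=C/[Si](C)(C)C)=[Cr](=C=O)(=C=O)(=C=O)(=C=O)=C=O | intermediate
17 | Cr(CO)3-bound dienylketene: furyl-C(=C=O)-CH=C(OMe)-CH=CH-SiMe3, ketene and vinylsilane arms cis on the central alkene, (R) side chain unchanged | CC(C)=CC[C@@H](OC(=O)CC(C)C)c1coc(C(=C=O)/C=C(OC)\C=C\[Si](C)(C)C)c1.[Cr].[C-]#[O+].[C-]#[O+].[C-]#[O+] | intermediate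
18 | Cr(CO)3-bound (R)-1-{5-[3-methoxy-6-oxo-5-(trimethylsilyl)cyclohexa-1,3-dien-1-yl]furan-3-yl}-4-methylpent-3-enyl isovalerate (ring sp3 carbon transient, unassigned) | CC(C)=CC[C@@H](OC(=O)CC(C)C)c1coc(C2=CC(OC)=CC([Si](C)(C)C)C2=O)c1.[Cr].[C-]#[O+].[C-]#[O+].[C-]#[O+] | intermediate
19 | tricarbonylchromium complex of 20 (metal on the new benzene ring) | CC(C)=CC[C@@H](OC(=O)CC(C)C)c1coc(-c2cc(OC)ccc2O[Si](C)(C)C)c1.[Cr].[C-]#[O+].[C-]#[O+].[C-]#[O+] | intermediate
20 | (R)-1-{5-[5-methoxy-2-(trimethylsilyloxy)phenyl]furan-3-yl}-4-methylpent-3-enyl isovalerate | CC(C)=CC[C@@H](OC(=O)CC(C)C)c1coc(-c2cc(OC)ccc2O[Si](C)(C)C)c1 | intermediate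
21 | (R)-1-[5-(2-hydroxy-5-methoxyphenyl)furan-3-yl]-4-methylpent-3-enyl isovalerate | CC(C)=CC[C@@H](OC(=O)CC(C)C)c1coc(-c2cc(OC)ccc2O)c1 | intermediate
22 | (R)-1-[5-(3,6-dioxocyclohexa-1,4-dien-1-yl)furan-3-yl]-4-methylpent-3-enyl isovalerate | CC(C)=CC[C@@H](OC(=O)CC(C)C)c1coc(C2=CC(=O)C=CC2=O)c1 | intermediate
23 | (R)-1-[5-(2,5-dihydroxyphenyl)furan-3-yl]-4-methylpent-3-enyl isovalerate | CC(C)=CC[C@@H](OC(=O)CC(C)C)c1coc(-c2cc(O)ccc2O)c1 | target

Total step count: 11.
Longest linear sequence: 9 steps (steps 2 to 7 and 9 to 11, from 4).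

Steps most likely to fail

**1. Step 9.** The terminal alkyne may oligomerise on chromium, the intermediate may cyclise before it takes up CO, or 16 may decay thermally before it is consumed.
- The fallback sets out from 3 and comes back at 21. It makes the furan–arene bond by cross-coupling instead of by ring construction.
- 3-Bromofuran undergoes bromine–lithium exchange (n-BuLi, THF, −78 °C) to 3-furyllithium F1. This is acylated with 3 and quenched cold with AcOH to give 1-(furan-3-yl)-4-methylpent-3-en-1-one F2.
- Reduction as in step 4 should give (R)-1-(furan-3-yl)-4-methylpent-3-en-1-ol F3, and acylation as in step 7 should give (R)-1-(furan-3-yl)-4-methylpent-3-enyl isovalerate F4.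
- Iridium-catalysed C–H borylation ([Ir(OMe)(cod)]2, dtbpy, B2pin2, THF, rt) is expected at the unhindered α-carbon remote from the branched side chain. It should give (R)-4-methyl-1-[5-(4,4,5,5-tetramethyl-1,3,2-dioxaborolan-2-yl)furan-3-yl]pent-3-enyl isovalerate F5.
- Suzuki–Miyaura coupling of F5 with 2-bromo-4-methoxyphenol (PdCl2(dppf), K3PO4, dioxane–H2O, 60 °C) gives 21, which enters the PhI(OAc)2 half of step 10.

**2. Step 3.** Three processes threaten this step:
- Proton transfer from the doubly activated CH2 of 3 to the basic furyllithium may outrun addition.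
- Lithium may migrate to the furan α-carbon.
- The alkene may slip into conjugation during work-up.

The fallback sets out from 6 (generated from 5 as before) and from 1, and comes back at 7. It forms the bond with a non-basic, configurationally fixed organometal.
- 6 is transmetallated with ZnCl2 (THF, −78 to 0 °C) to [5-(1,3-dioxolan-2-yl)furan-3-yl]zinc chloride F6.
- Acid 1 is converted with (COCl)2 and catalytic DMF in CH2Cl2 into 4-methylpent-3-enoyl chloride F7.
- Negishi acylation of F6 with F7 (Pd(PPh3)4 cat., THF, 0 °C to rt) gives 7 under neutral conditions.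

**3. Step 4.** Facial selectivity may be poor because the small furan ring and the unbranched chain differ little in size, and turnover may be slow at the low temperature needed to spare the alkene.
- The fallback sets out from 6 and comes back at 8. It sets the stereocentre in a C–C bond formation, and it also bypasses step 3.
- 6 is quenched with DMF (−78 °C, then aqueous NH4Cl) to 5-(1,3-dioxolan-2-yl)furan-3-carbaldehyde F8.
- Brown allylboration with (+)-Ipc2B(allyl), the reagent derived from (−)-α-pinene (Et2O, −78 °C, then NaOH/H2O2), should give (R)-1-[5-(1,3-dioxolan-2-yl)furan-3-yl]but-3-en-1-ol F9 through the chair-like transition state governed by the isopinocampheyl groups.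
- Cross-metathesis of F9 with excess 2-methyl-2-butene (second-generation Grubbs catalyst, RuCl2(=CHPh)(PCy3)(H2IMes), CH2Cl2, 40 °C) installs the prenyl terminus and gives 8.

Further compounds
F1 | step 9 | 3-furyllithium | [Li]c1ccoc1
F2 | step 9 | 1-(furan-3-yl)-4-methylpent-3-en-1-one | CC(C)=CCC(=O)c1ccoc1
F3 | step 9 | (R)-1-(furan-3-yl)-4-methylpent-3-en-1-ol | CC(C)=CC[C@@H](O)c1ccoc1
F4 | step 9 | (R)-1-(furan-3-yl)-4-methylpent-3-enyl isovalerate | CC(C)=CC[C@@H](OC(=O)CC(C)C)c1ccoc1
F5 | step 9 | (R)-4-methyl-1-[5-(4,4,5,5-tetramethyl-1,3,2-dioxaborolan-2-yl)furan-3-yl]pent-3-enyl isovalerate | CC(C)=CC[C@@H](OC(=O)CC(C)C)c1coc(B2OC(C)(C)C(C)(C)O2)c1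
F6 | step 3 | [5-(1,3-dioxolan-2-yl)furan-3-yl]zinc chloride | Cl[Zn]c1coc(C2OCCO2)c1
F7 | step 3 | 4-methylpent-3-enoyl chloride | CC(C)=CCC(=O)Cl
F8 | step 4 | 5-(1,3-dioxolan-2-yl)furan-3-carbaldehyde | O=Cc1coc(C2OCCO2)c1
F9 | step 4 | (R)-1-[5-(1,3-dioxolan-2-yl)furan-3-yl]but-3-en-1-ol | C=CC[C@@H](O)c1coc(C2OCCO2)c1
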